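## Structural features

The skeleton is numbered along the chain from the acetoxy carbon: C1 (OAc), C2, C3 (Me), O4, C5, C6, C7 (Br), C8 (Me2), O9, C10 (Me), C11, C12, C13 (OH). The target is a cyclohexane (C1, C2, C3, C13, C12, C11) whose C3 and C11 are spanned by O4–C5–C10, a 2-oxabicyclo[3.2.2]nonane. A tetrahydropyran (C5, C6, C7, C8, O9, C10) is cis-fused to the oxepane along C5–C10. There are seven stereocentres (1S, 3R, 5S, 7S, 10S, 11R, 13R). C10/C11 and C10/C5 are contiguous, C3/C13 are adjacent, and the C1 oxygen is cis to the C11–C10 bond. Three oxygen-bearing carbons are fully substituted (C3, C8, C10) and two of them are stereogenic. The fragile groups are the secondary C7 bromide (elimination or fragmentation with base, loss to reducing agents), the C1 acetate, the tertiary ethers (ionisation by acid), and a C13 hydroxyl that must stay free while C1 is acylated. The real difficulty is twofold: the congested C–O bonds at C10, C8 and C3, and a bromine on C7 next to the gem-dimethyl carbon (no realistic displacement), trans to O4 and cis to the C10 methyl. The key step uses the pyran ring pattern of oxygen on C5, bromine on C7 and a fully substituted C8 beside O9. This is the pattern of a 2H-pyran-3(6H)-one (C5 ketone, C6=C7 enone, C8 ketal), which a 5-methylfuran on the tertiary carbinol C10 delivers on oxidation.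

## Logic of the disconnections

26 to 24: the C3–O4 bond is cut and the C13 hydroxyl is traced to an epoxide across C3–C13 (25). This removes the bridged oxepane and two stereocentres and leaves a pyran attached to a cyclohexene. The forward step needs epoxidation anti to the C1 and C11 substituents and attack of the C5 hydroxyl at the tertiary C3 with inversion. The acetate is placed on C1 before this step so that the C13 hydroxyl is born free and no late differentiation of two secondary alcohols is needed.

24 to 21: the acetate and the C5 silyl ether are functional-group changes, and one C8–CH3 bond is cut. This turns the gem-dimethyl carbon into the ketal carbon of 21, in which C8 is tied to the C1 oxygen. The forward step must ionise the C8–O(C1) bond and not C8–O9, and must free the C1 hydroxyl as the only hydroxyl of 22.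

21 to 17: the C5–H and C7–Br bonds are cut, giving the bridged enone 17. Two stereocentres disappear. The forward steps need both nucleophiles to enter from the convex face of the bicyclic ketal, which the C1–O–C8 bridge enforces. A monocyclic pyranone would be expected to give the opposite sense at both centres.

17 to 16: the C8–O(C1) ketal bond is cut and the C1 oxygen is returned to its silyl ether. The forward step is a desilylation with ketalisation that makes the temporary tether.

16 to 14 (key disconnection): the O9–C8 bond is cut and the pyranone is folded back to a 5-methylfuran on the C10 carbinol. One ring and the whole C5 to C8 oxidation pattern are traded for an aromatic ring. The forward oxidation must spare the ring alkene and use the C10 hydroxyl only.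

14 to 11 and 12: the C10–C5 bond (carbinol to furan) is cut. The forward addition must set C10 from C11. With a non-chelating silyl ether on C1, Felkin–Anh control gives 10S only if the furyl group is the nucleophile and the methyl group is already on the ketone, so the methyl ketone 11 is the electrophile.

11 to 8: the C10–CH3 bond and the silyl ether are removed through the Weinreb amide 9/10. This is a plain acyl substitution on an auxiliary-bearing ring.

8 to 7: the C3=C13 double bond is cut by retro-metathesis to a diene. The forward ring closure is a six-membered metathesis that touches no stereocentre.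

7 to 3 and 5: the C11–C1 bond is cut as a syn aldol. This sets both ring stereocentres (cis on the later ring) from the auxiliary in one step and reduces the problem to 1, 2 and 4.

## Other disconnections considered

Alternative 1: The C12–C13 bond is cut. In the forward step SmI2 (divalent samarium) would reduce the C13 aldehyde of the oxepanone A1 to a ketyl, which adds to the exocyclic methylene C12 of the C1 enone and gives the tricyclic ketol A2.
- In its favour: it is a well-known ketyl–olefin closure of a six-membered ring and it creates C13 and C11 in the key step, where the chosen key step creates no stereocentre; on that count it is the better plan. It also distinguishes C1 (ketone) from C13 (alcohol) by oxidation level, which is at least the equal of the protecting-group solution chosen here.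
- Against it: the ketyl sits on a carbon that carries O4, so reductive cleavage of the C3–O4 bond is a likely competing path. The C7 bromide is exposed to a strong one-electron reductant. A1 already contains the bromopyran, the oxepanone and a quaternary α-alkoxy aldehyde, so the hard C–O bonds must be made before the key step with no help from it. A2 still needs a face-selective C1 reduction and acetylation beside a free C13 hydroxyl.
- Overall the chosen plan should be shorter and exposes the bromide to milder reagents.

Alternative 2: The C10–C11 bond is cut. In the forward step the trivalent iridium photocatalyst Ir[dF(CF3)ppy]2(dtbbpy)PF6 would oxidise the C10 carboxylate of A3. Loss of CO2 gives a tertiary α-oxy radical that adds to C11 of the tethered cyclohexenone and gives the tricyclic C13 ketone A4.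
- In its favour: a radical is a sound way to join a fully substituted carbon to a ring carbon. The bromide should survive the mild reductant. The C1 acetate is already in place, so only a ketone reduction separates A4 from the target; that endgame is shorter than the chosen one.
- Against it: the closure is a seven-membered radical cyclisation that competes with simple reduction of the radical. C10 and C11 are both set with only the tether as control. A3 needs an intermolecular tertiary ether bond C3–O4 between two hindered fragments, for which no dependable method exists, and it carries a γ-acetoxy enone prone to elimination.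
- The chosen plan has C10–C11 present from the first step and forms C3–O4 intramolecularly, so it is the safer on structure even if its endgame is longer.

Alternative 3: The O9–C10 and C3–O4 bonds are cut. Camphorsulfonic acid would make the C8 hydroxyl of the bromohydrin diepoxide A5 open the C5–C10 epoxide at C10, and the freed C5 oxygen open the ring epoxide at C3, giving the silyl ether A6.
- In its favour: two rings and two C–O bonds form in one stereospecific step, and on step count this is the better plan. The second ring closure is the same event as step 16 of the chosen route, so the two plans are equal there.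
- Against it: the C7 stereocentre must be set in an open chain (bromohydrin formation on a trisubstituted alkene has no facial control). Two different trisubstituted alkenes must be epoxidised with defined and different facial sense. The first opening must go six-membered at C10 and not five-membered at C5. A6 ends with a free C13 hydroxyl next to a C1 silyl ether, so the final acetylation must discriminate two secondary alcohols.
- The chosen plan sets C7 and C5 on a rigid bicycle and C10 by carbonyl addition, at the cost of more steps.

Key step: step 9

Remark: the hemiketal carbon C8 of 16 is taken as a mixture of epimers, which converge in step 10; the skeleton locants defined above are used for every intermediate.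

## Route

Step 1
Reactants: 1 (R)-4-benzyl-1,3-oxazolidin-2-one; 2 pent-4-enoyl chloride
Product: 3 (R)-4-benzyl-3-(pent-4-enoyl)-1,3-oxazolidin-2-one
Conditions: n-BuLi, THF, −78 °C; then 2, −78 to 0 °C
Reagents that add atoms: none
Why: N-acylation of the lithiated oxazolidinone, the standard preparation of an Evans imide.

Step 2
Reactants: 4 3-methylbut-3-en-1-ol
Product: 5 3-methylbut-3-enal (used at once as a cold solution)
Conditions: Dess–Martin periodinane, NaHCO3, CH2Cl2, 0 °C
Reagents that add atoms: none
Why: Dess–Martin oxidation of a primary alcohol under buffered, cold conditions, which should keep the double bond from moving into conjugation.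

Step 3
Reactants: 3 (R)-4-benzyl-3-(pent-4-enoyl)-1,3-oxazolidin-2-one; 5 3-methylbut-3-enal
Product: 7 (R)-4-benzyl-3-[(2R,3S)-3-hydroxy-5-methyl-2-(prop-2-en-1-yl)hex-5-enoyl]-1,3-oxazolidin-2-one, via dibutylboron enolate 6 (not isolated)
Conditions: Bu2BOTf, i-Pr2NEt, CH2Cl2, 0 °C; 5, −78 to 0 °C; pH 7 buffer, MeOH, H2O2
Reagents that add atoms: none
Why: Evans syn aldol: the Z-boron enolate reacts through a Zimmerman–Traxler chair on the face away from the benzyl group, setting C11 (R) and C1 (S); the syn relation becomes the cis relation on the ring.

Step 4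
Reactants: 7 the aldol adduct of step 3
Product: 8 (R)-4-benzyl-3-[(1R,6S)-6-hydroxy-4-methylcyclohex-3-ene-1-carbonyl]-1,3-oxazolidin-2-one
Conditions: second-generation Grubbs catalyst (H2IMes)(PCy3)Cl2Ru=CHPh (3 mol %), CH2Cl2, 40 °C
Reagents that add atoms: none
Why: ring-closing metathesis of a monosubstituted and a 1,1-disubstituted alkene to the trisubstituted cyclohexene C3=C13 with loss of ethene; no stereocentre is touched.

Step 5
Reactants: 8 the cyclohexene imide of step 4
Product: 9 (1R,6S)-6-hydroxy-N-methoxy-N,4-dimethylcyclohex-3-ene-1-carboxamide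
Conditions: Me3Al, MeNHOMe·HCl, THF, −20 to 0 °C
Reagents that add atoms: N,O-dimethylhydroxylamine hydrochloride, CNOC.Cl
Why: aluminium amide transamidation of an aldol imide, helped by the free β-hydroxyl, gives the Weinreb amide and returns the auxiliary.

Step 6
Reactants: 9 the hydroxy Weinreb amide
Product: 10 (1R,6S)-6-[tert-butyl(dimethyl)silyloxy]-N-methoxy-N,4-dimethylcyclohex-3-ene-1-carboxamide
Conditions: TBSOTf, 2,6-lutidine, CH2Cl2, −78 to 0 °C
Reagents that add atoms: tert-butyldimethylsilyl triflate, CC(C)(C)[Si](C)(C)OS(=O)(=O)C(F)(F)F
Why: silylation of the secondary alcohol; the bulky, non-chelating ether is needed for the stereocontrol of step 8 and blocks the C1 oxygen in step 9.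

Step 7
Reactants: 10 the silylated Weinreb amide
Product: 11 1-[(1R,6S)-6-[tert-butyl(dimethyl)silyloxy]-4-methylcyclohex-3-en-1-yl]ethan-1-one
Conditions: MeMgBr, THF, −20 to 0 °C
Reagents that add atoms: methylmagnesium bromide, C[Mg]Br
Why: Weinreb ketone synthesis; the chelated tetrahedral intermediate stops at the ketone and shields the α-centre C11 from enolisation until the quench.

Step 8
Reactants: 11 the methyl ketone; 12 2-methylfuran
Product: 14 (1S)-1-[(1R,6S)-6-[tert-butyl(dimethyl)silyloxy]-4-methylcyclohex-3-en-1-yl]-1-(5-methylfuran-2-yl)ethan-1-ol, via 5-methyl-2-furyllithium 13 (not isolated)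
Conditions: 12, n-BuLi, THF, 0 °C; then 11, −78 °C
Reagents that add atoms: none
Why: 1,2-addition of a 2-furyllithium under Felkin–Anh control: the furyl group enters anti to the C11–C1 bond (the branch with the silyloxy group) and past the C11 hydrogen, which should give 10S. The reverse order (methyl reagent onto a furyl ketone) would need chelation to the C1 oxygen, which a silyl ether does not offer, so it is not used.

Step 9
Reactants: 14 the tertiary furyl carbinol
Product: 16 (2S)-6-hydroxy-2,6-dimethyl-2-[(1R,6S)-6-[tert-butyl(dimethyl)silyloxy]-4-methylcyclohex-3-en-1-yl]-2H-pyran-3(6H)-one (both C6 epimers), via Z-ene-dione 15 (not isolated)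
Conditions: NBS (1.05 equiv), NaHCO3, THF–H2O (4:1), 0 °C
Reagents that add atoms: water, O
Why: NBS brominates the electron-rich 2,5-dialkylfuran, water adds at the other α-carbon, and loss of HBr opens the dihydrofuran to the Z-ene-dione 15. The tertiary C10 hydroxyl then adds to the C8 ketone in a 6-exo-trig hemiketalisation that forms O9–C8 and closes the pyranone ring. This is the Achmatowicz rearrangement of a tertiary 2-furyl carbinol. The only new stereocentre is the hemiketal carbon C8, which forms as a mixture under anomeric control, converges in step 10 and is erased in step 14; C1, C10 and C11 are untouched. The step needs the furan to react before the trisubstituted ring alkene: the furan is far more nucleophilic, and one equivalent of NBS at 0 °C secures this. It also needs the C10 hydroxyl to be the only internal nucleophile, which the silyl ether on C1 secures by preventing a five-membered hemiketal at C5. The bicarbonate buffer should keep the tertiary furyl carbinol from ionising.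

Step 10
Reactants: 16 the hemiketal
Product: 17 bridged enone ketal, (2S,6S,6aR,10aS)-2,6,9-trimethyl-6a,7,10,10a-tetrahydro-2H-2,6-epoxy-1-benzoxocin-5(6H)-one (C8 bonded to O9 and to the C1 oxygen; C5 ketone; C6=C7)
Conditions: 48% aq HF, MeCN, 0 °C to rt
Reagents that add atoms: none
Why: acidic desilylation followed by bicycloketalisation: the freed C1 hydroxyl captures the C8 oxocarbenium ion and closes a six-membered 1,3-dioxane (2,9-dioxabicyclo[3.3.1]nonenone), a known fate of Achmatowicz products with a 1,3-related hydroxyl. The bridge can only form with the C1 oxygen and C11 on the same face of the pyranone, so both C8 epimers give one ketal.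

Step 11
Reactants: 17 the bridged enone ketal
Product: 19 bridged β-bromo ketone (7S; bromine on C7 on the face away from the O–C1–C11 bridge, C6 saturated), via silyl enol ether 18 (not isolated)
Conditions: Me3SiBr, CH2Cl2, −78 to −30 °C; then pH 7 buffer
Reagents that add atoms: bromotrimethylsilane, C[Si](C)(C)Br
Why: 1,4-addition of a halosilane to an enone (bromide to C7, silicon to the carbonyl oxygen) followed by hydrolysis. As in conjugate additions to levoglucosenone-type bridged enones, the nucleophile should enter on the convex face anti to the three-atom bridge, which sets 7S. The aprotic reagent should leave the ring alkene alone.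

Step 12
Reactants: 19 the bridged β-bromo ketone
Product: 20 bridged bromo alcohol (5S; C5 hydroxyl on the side of C11, trans to bromine)
Conditions: NaBH4, CeCl3·7H2O, MeOH, −78 °C
Reagents that add atoms: none
Why: Luche-type carbonyl reduction; hydride should approach C5 anti to the C10–C11 bond, which the bicycle holds perpendicular to the carbonyl plane, giving the equatorial alcohol syn to C11. The cold, nearly neutral medium should avoid E1cB loss of HBr.

Step 13
Reactants: 20 the bridged bromo alcohol
Product: 21 the C5 triethylsilyl ether of 20
Conditions: Et3SiCl, imidazole, DMAP, DMF, rt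
Reagents that add atoms: chlorotriethylsilane, CC[Si](Cl)(CC)CC
Why: silylation of the only free hydroxyl, so that the C1 hydroxyl released in step 14 can be acetylated without competition.

Step 14
Reactants: 21 the silylated bridged ketal
Product: 22 (1S,6R)-6-[(2S,3S,5S)-5-bromo-2,6,6-trimethyl-3-(triethylsilyloxy)oxan-2-yl]-3-methylcyclohex-3-en-1-ol
Conditions: Me3Al (4 equiv), CH2Cl2, −78 °C to rt
Reagents that add atoms: trimethylaluminium, C[Al](C)C
Why: Lewis-acid opening of a bicyclic ketal by an organoaluminium reagent. Cleavage of C8–O(C1) leaves a six-membered oxocarbenium ion (cleavage of C8–O9 would leave an eight-membered one), and methyl transfer to C8 gives the gem-dimethyl carbon. C8 ceases to be stereogenic and the C1 hydroxyl is freed.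

Step 15
Reactants: 22 the oxanyl cyclohexenol
Product: 24 (1S,6R)-6-[(2S,3S,5S)-5-bromo-3-hydroxy-2,6,6-trimethyloxan-2-yl]-3-methylcyclohex-3-en-1-yl acetate, via silyl ether acetate 23 (not isolated)
Conditions: Ac2O, DMAP, pyridine, CH2Cl2, rt; then HF·pyridine, THF, 0 °C to rt
Reagents that add atoms: acetic anhydride, CC(=O)OC(C)=O
Why: DMAP-catalysed acetylation of the only free hydroxyl, then fluoride cleavage of the triethylsilyl ether, which leaves the acetate, the bromide and the alkene alone.

Step 16
Reactants: 24 the hydroxy acetate
Product: 26 target CNP0247588.2 (1S,3R,5S,7S,10S,11R,13R; C1 acetate, C13 alcohol, C7 bromide), via epoxy alcohol 25 (not isolated)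
Conditions: m-CPBA, CH2Cl2, 0 °C; then CSA (10 mol %), 0 °C to rt
Reagents that add atoms: 3-chloroperoxybenzoic acid, OOC(=O)c1cccc(Cl)c1
Why: Prilezhaev epoxidation on the face anti to the pseudoaxial C1 acetate and the C11 substituent, then acid-catalysed opening of the epoxide by the C5 hydroxyl at the tertiary C3 with inversion. This forms C3–O4, closes the seven-membered ring and leaves the C13 hydroxyl trans to O4, setting 3R and 13R. The closest known case is the closure of terpineol epoxide to hydroxy-cineole through a boat.

## Compound list

1 | (R)-4-benzyl-1,3-oxazolidin-2-one | O=C1N[C@H](Cc2ccccc2)CO1 | starting material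
2 | pent-4-enoyl chloride | C=CCCC(Cl)=O | starting material
3 | (R)-4-benzyl-3-(pent-4-enoyl)-1,3-oxazolidin-2-one | C=CCCC(=O)N1[C@H](Cc2ccccc2)COC1=O | intermediate
4 | 3-methylbut-3-en-1-ol | CC(=C)CCO | starting material
5 | 3-methylbut-3-enal | CC(=C)CC=O | intermediate
6 | Z-dibutylboron enolate of 3 | C=CC/C=C(\OB(CCCC)CCCC)N1[C@H](Cc2ccccc2)COC1=O | intermediate (not isolated)
7 | (R)-4-benzyl-3-[(2R,3S)-3-hydroxy-5-methyl-2-(prop-2-en-1-yl)hex-5-enoyl]-1,3-oxazolidin-2-one | C=CC[C@H]([C@@H](O)CC(C)=C)C(=O)N1[C@H](Cc2ccccc2)COC1=O | intermediate
8 | (R)-4-benzyl-3-[(1R,6S)-6-hydroxy-4-methylcyclohex-3-ene-1-carbonyl]-1,3-oxazolidin-2-one | O=C([C@@H]1CC=C(C)C[C@@H]1O)N2[C@H](Cc3ccccc3)COC2=O | intermediate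
9 | (1R,6S)-6-hydroxy-N-methoxy-N,4-dimethylcyclohex-3-ene-1-carboxamide | CON(C)C(=O)[C@@H]1CC=C(C)C[C@@H]1O | intermediate
10 | (1R,6S)-6-[tert-butyl(dimethyl)silyloxy]-N-methoxy-N,4-dimethylcyclohex-3-ene-1-carboxamide | CON(C)C(=O)[C@@H]1CC=C(C)C[C@@H]1O[Si](C)(C)C(C)(C)C | intermediate
11 | 1-[(1R,6S)-6-[tert-butyl(dimethyl)silyloxy]-4-methylcyclohex-3-en-1-yl]ethan-1-one | CC(=O)[C@@H]1CC=C(C)C[C@@H]1O[Si](C)(C)C(C)(C)C | intermediate
12 | 2-methylfuran | Cc1ccco1 | starting material
13 | 5-methyl-2-furyllithium | [Li]c1ccc(C)o1 | intermediate (not isolated)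
14 | (1S)-1-[(1R,6S)-6-[tert-butyl(dimethyl)silyloxy]-4-methylcyclohex-3-en-1-yl]-1-(5-methylfuran-2-yl)ethan-1-ol | Cc1ccc(o1)[C@@](C)(O)[C@@H]2CC=C(C)C[C@@H]2O[Si](C)(C)C(C)(C)C | intermediate
15 | (3Z,6S)-6-hydroxy-6-[(1R,6S)-6-[tert-butyl(dimethyl)silyloxy]-4-methylcyclohex-3-en-1-yl]hept-3-ene-2,5-dione | CC(=O)/C=C\C(=O)[C@@](C)(O)[C@@H]1CC=C(C)C[C@@H]1O[Si](C)(C)C(C)(C)C | intermediate (not isolated)
16 | (2S)-6-hydroxy-2,6-dimethyl-2-[(1R,6S)-6-[tert-butyl(dimethyl)silyloxy]-4-methylcyclohex-3-en-1-yl]-2H-pyran-3(6H)-one (one C6 epimer drawn) | C[C@@]1(O)C=CC(=O)[C@@](C)(O1)[C@@H]2CC=C(C)C[C@@H]2O[Si](C)(C)C(C)(C)C | intermediate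
17 | bridged enone ketal (C8 ketal to O9 and the C1 oxygen, C5 ketone, C6=C7) | C[C@@]1(O3)C=CC(=O)[C@@](C)(O1)[C@@H]2CC=C(C)C[C@@H]23 | intermediate
18 | C5 trimethylsilyl enol ether of the C7 bromide | C[C@@]1(O3)[C@@H](Br)C=C(O[Si](C)(C)C)[C@@](C)(O1)[C@@H]2CC=C(C)C[C@@H]23 | intermediate (not isolated)
19 | bridged (7S)-β-bromo ketone | C[C@@]1(O3)[C@@H](Br)CC(=O)[C@@](C)(O1)[C@@H]2CC=C(C)C[C@@H]23 | intermediate
20 | bridged (5S,7S)-bromo alcohol | C[C@@]1(O3)[C@@H](Br)C[C@H](O)[C@@](C)(O1)[C@@H]2CC=C(C)C[C@@H]23 | intermediate
21 | C5 triethylsilyl ether of 20 | C[C@@]1(O3)[C@@H](Br)C[C@H](O[Si](CC)(CC)CC)[C@@](C)(O1)[C@@H]2CC=C(C)C[C@@H]23 | intermediate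
22 | (1S,6R)-6-[(2S,3S,5S)-5-bromo-2,6,6-trimethyl-3-(triethylsilyloxy)oxan-2-yl]-3-methylcyclohex-3-en-1-ol | CC1(C)[C@@H](Br)C[C@H](O[Si](CC)(CC)CC)[C@@](C)(O1)[C@@H]2CC=C(C)C[C@@H]2O | intermediate
23 | acetate of 22 | CC1(C)[C@@H](Br)C[C@H](O[Si](CC)(CC)CC)[C@@](C)(O1)[C@@H]2CC=C(C)C[C@@H]2OC(C)=O | intermediate (not isolated)
24 | (1S,6R)-6-[(2S,3S,5S)-5-bromo-3-hydroxy-2,6,6-trimethyloxan-2-yl]-3-methylcyclohex-3-en-1-yl acetate | CC1(C)[C@@H](Br)C[C@H](O)[C@@](C)(O1)[C@@H]2CC=C(C)C[C@@H]2OC(C)=O | intermediate
25 | C3–C13 epoxide of 24, oxirane oxygen anti to the acetoxy and oxanyl groups | CC1(C)[C@@H](Br)C[C@H](O)[C@@](C)(O1)[C@@H]2C[C@H]3O[C@@]3(C)C[C@@H]2OC(C)=O | intermediate (not isolated)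
26 | CNP0247588.2 | CC(=O)O[C@H]1C[C@@]2(C)O[C@H]3C[C@H](Br)C(C)(C)O[C@@]3(C)[C@@H]1C[C@H]2O | target

## Step count and least certain steps

Total: 16 steps. Longest linear sequence: 15 steps (steps 1 and 3 to 16 from 1 and 2, or steps 2 to 16 from 4).

Step 14. The α-bromo ketal may fail to ionise, or the oxocarbenium ion may lose a proton to an enol ether before methyl transfer, because the bromine on C7 withdraws electron density from C8. Fallback from 21: opening with PhSSiMe3 and ZnI2 (known for anhydro sugars) to the phenylthio ketal F1; oxidation at sulfur with (NH4)6Mo7O24 and H2O2 to the sulfone F2; displacement of the sulfonyl group by Me3Al. This returns to the route at 22.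

Step 16. The C5 hydroxyl may attack the secondary epoxide carbon C13 through a chair (six-membered ring) in place of the tertiary C3, or the C1 acetate carbonyl may take part at C3. Fallback from 24: dihydroxylation with OsO4 (catalytic) and N-methylmorpholine N-oxide on the face anti to the acetate to the cis diol F3; ionisation of the tertiary C3 hydroxyl with BF3·OEt2 at low temperature, so that only C3 is electrophilic and the C5 hydroxyl closes the ether from the side of C11. This returns at 26.

Step 12. Hydride may be delivered from the concave face, because the axial bromine on C7 crowds the convex trajectory at C5. Fallback from 19: reagent-controlled Corey–Bakshi–Shibata reduction (oxazaborolidine and catecholborane, the catalyst enantiomer matched to convex-face delivery), returning at 20. This fallback makes no new compound (F0).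

Step 9 (key step). Over-oxidation is the main danger: bromohydrin formation at the ring alkene once the furan is consumed, or ionisation of the tertiary carbinol if the medium turns acidic. Fallback from 14: photooxygenation with singlet oxygen (O2, tetraphenylporphyrin, light, CH2Cl2, −78 °C) to the furan endoperoxide F4, then reduction with Me2S. This gives 15 and returns at 16.

Step 8. Facial selectivity of the addition may be poor, or the methyl ketone may be enolised by the aryllithium. Fallback from 10: addition of 13 to the Weinreb amide to give the furyl ketone F5; desilylation (HF, MeCN) to the β-hydroxy ketone F6; chelation-controlled addition of excess MeMgBr through the magnesium alkoxide to the diol F7 (the chelate model gives the same 10S); selective silylation of the secondary hydroxyl (TBSOTf, 2,6-lutidine). This returns at 14.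

## Further compounds

F1 | step 14 | phenylthio ketal (C8 epimers), C1 alcohol | CC1(Sc2ccccc2)[C@@H](Br)C[C@H](O[Si](CC)(CC)CC)[C@@](C)(O1)[C@@H]3CC=C(C)C[C@@H]3O
F2 | step 14 | C8 phenylsulfonyl ketal | CC1(S(=O)(=O)c2ccccc2)[C@@H](Br)C[C@H](O[Si](CC)(CC)CC)[C@@](C)(O1)[C@@H]3CC=C(C)C[C@@H]3O
F3 | step 16 | C3,C13 cis diol of 24 (both hydroxyls anti to the acetate) | CC1(C)[C@@H](Br)C[C@H](O)[C@@](C)(O1)[C@@H]2C[C@@H](O)[C@@](C)(O)C[C@@H]2OC(C)=O
F0 | step 12 | none | none
F4 | step 9 | furan endoperoxide of 14 | CC12OOC(C=C1)(O2)[C@@](C)(O)[C@@H]3CC=C(C)C[C@@H]3O[Si](C)(C)C(C)(C)C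
F5 | step 8 | [(1R,6S)-6-[tert-butyl(dimethyl)silyloxy]-4-methylcyclohex-3-en-1-yl](5-methylfuran-2-yl)methanone | Cc1ccc(o1)C(=O)[C@@H]2CC=C(C)C[C@@H]2O[Si](C)(C)C(C)(C)C
F6 | step 8 | [(1R,6S)-6-hydroxy-4-methylcyclohex-3-en-1-yl](5-methylfuran-2-yl)methanone | Cc1ccc(o1)C(=O)[C@@H]2CC=C(C)C[C@@H]2O
F7 | step 8 | (1S,6R)-6-[(1S)-1-hydroxy-1-(5-methylfuran-2-yl)ethyl]-3-methylcyclohex-3-en-1-ol | Cc1ccc(o1)[C@@](C)(O)[C@@H]2CC=C(C)C[C@@H]2O
A1 | alternative 1 | oxepanone with C13 aldehyde on C3 and exocyclic methylene C12 on C11 | O=C1C[C@](C)(C=O)O[C@H]2C[C@H](Br)C(C)(C)O[C@@]2(C)C1=C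
A2 | alternative 1 | tricyclic C1 ketone with free C13 hydroxyl | O=C1C[C@@]2(C)O[C@H]3C[C@H](Br)C(C)(C)O[C@@]3(C)[C@@H]1C[C@H]2O
A3 | alternative 2 | C10 carboxylic acid tethered through O4 to the C13 cyclohexenone | CC(=O)O[C@H]1C[C@@](C)(O[C@H]2C[C@H](Br)C(C)(C)O[C@@]2(C)C(O)=O)C(=O)C=C1
A4 | alternative 2 | tricyclic C13 ketone | CC(=O)O[C@H]1C[C@@]2(C)O[C@H]3C[C@H](Br)C(C)(C)O[C@@]3(C)[C@@H]1CC2=O
A5 | alternative 3 | bromohydrin diepoxide | CC(C)(O)[C@@H](Br)C[C@@H]1O[C@]1(C)[C@@H]2C[C@H]3O[C@@]3(C)C[C@@H]2O[Si](C)(C)C(C)(C)C
A6 | alternative 3 | C1 tert-butyldimethylsilyl ether of the deacetyl target | CC(C)(C)[Si](C)(C)O[C@H]1C[C@@]2(C)O[C@H]3C[C@H](Br)C(C)(C)O[C@@]3(C)[C@@H]1C[C@H]2O
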